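The route rests on the C5–C6 bond (C5 = ring-fusion CH, C6 = carbinol CH of the seven-membered ring). It exploits the aldol pattern C4(O)–C5–C6(OH) that spans both rings: the five-membered ring is made as a C4 ketone whose regiodefined enol silane at C5 attacks a C6 acetal on the Z-alkenyl side chain at C1. This Mukaiyama aldol condensation closes the cycloheptene in one operation and gives a C5=C6 enone. Catalyst-controlled conjugate borylation then sets C6, C5 equilibrates to the trans ring fusion, and isopropyl addition with in situ vanilloylation, desilylation and hydroxyl-directed epoxidation finish the target.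

Key step: step 6

Numbering used in the text: C1 = methyl-bearing ring-fusion carbon, C2 and C3 = CH2 groups of the five-membered ring, C4 = ester- and isopropyl-bearing carbon, C5 = ring-fusion CH, C6 = CH(OH), C7 = CH2, C8 = methyl-bearing epoxide carbon, C9 = epoxide CH, C10 = CH2 next to C1. The β face is the face of the C1 methyl group; in the target O4 is β, H5 is α, O6 is α and the epoxide is α.

Assumption: the ligand enantiomers named in steps 5 and 7 are taken to be the ones that deliver to the stated faces (Si face of C1, Si face of C6); if the sense were reversed, the mirror-image ligand would be used.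

Step 1
Reactants: 1 but-2-yn-1-ol
Product: 3 (2Z)-3-iodobut-2-en-1-ol, via alkenylalanate 2 (not isolated)
Conditions: NaAlH2(OCH2CH2OMe)2 (Red-Al), Et2O, 0 °C to rt; then I2, THF, −78 to 0 °C
Reagents that add atoms: iodine, II
Why: Hydroxyl-directed trans-hydroalumination of the propargylic alcohol should give the cyclic alkenylalanate 2, and iodinolysis of the C–Al bond with retention gives the Z vinyl iodide (hydroalumination–iodination).

Step 2
Reactants: 3 (2Z)-3-iodobut-2-en-1-ol; 4 (1,3-dioxolan-2-ylmethyl)zinc bromide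
Product: 5 (2Z)-4-(1,3-dioxolan-2-yl)-3-methylbut-2-en-1-ol
Conditions: 4 (3 equiv, THF solution), Pd(PPh3)4 (5 mol %), THF, 50 °C
Reagents that add atoms: none
Why: Negishi coupling of the vinyl iodide with the alkylzinc bromide should proceed with retention of the Z geometry, the first equivalent of 4 only deprotonating the alcohol.

Step 3
Reactants: 5 (2Z)-4-(1,3-dioxolan-2-yl)-3-methylbut-2-en-1-ol
Product: 7 2-[(2Z)-4-chloro-2-methylbut-2-en-1-yl]-1,3-dioxolane, via allylic mesylate 6 (not isolated)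
Conditions: MsCl, 2,4,6-collidine, LiCl, DMF, 0 °C
Reagents that add atoms: lithium chloride, [Li+].[Cl-]
Why: Mesylation and in situ SN2 displacement by chloride (standard allylic alcohol to allylic chloride conversion) should leave the acetal and the Z alkene untouched.

Step 4
Reactants: 7 2-[(2Z)-4-chloro-2-methylbut-2-en-1-yl]-1,3-dioxolane; 8 3-ethoxycyclopent-2-en-1-one
Product: 11 3-[(2Z)-4-(1,3-dioxolan-2-yl)-3-methylbut-2-en-1-yl]cyclopent-2-en-1-one, via allylbarium chloride 9 (not isolated), via barium alkoxide adduct 10 (not isolated)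
Conditions: activated barium (from BaI2 and 2 equiv lithium biphenylide), THF, −78 °C, 7; then 8, −78 °C; then 0.5 M HCl, 0 °C
Reagents that add atoms: water, O
Why: Allylbarium reagents add to carbonyl groups at their unsubstituted α-carbon with retention of alkene geometry, so 1,2-addition to the vinylogous ester and acid hydrolysis (Stork–Danheiser transposition) should give the β-substituted enone.

Step 5
Reactants: 11 3-[(2Z)-4-(1,3-dioxolan-2-yl)-3-methylbut-2-en-1-yl]cyclopent-2-en-1-one
Product: 13 triethyl({(3R)-3-[(2Z)-4-(1,3-dioxolan-2-yl)-3-methylbut-2-en-1-yl]-3-methylcyclopent-1-en-1-yl}oxy)silane, via aluminium enolate 12 (not isolated)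
Conditions: Me3Al (3 equiv), copper thiophene-2-carboxylate (monovalent copper, 5 mol %), phosphoramidite L1 = O,O'-[(R)-1,1'-binaphthalene-2,2'-diyl] N,N-bis[(S)-1-phenylethyl]phosphoramidite (10 mol %), Et2O, −30 °C; then Et3SiOTf, −78 °C; Et3N
Reagents that add atoms: trimethylaluminium, C[Al](C)C; triethylsilyl trifluoromethanesulfonate, CC[Si](CC)(CC)OS(=O)(=O)C(F)(F)F
Why: Copper-catalysed asymmetric conjugate addition of Me3Al to the β-substituted cyclopentenone should create the quaternary stereocentre C1 under ligand control (methyl to the Si face of C1), and O-silylation of the aluminium enolate fixes the C4–C5 enol regiochemistry.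

Step 6
Reactants: 13 triethyl({(3R)-3-[(2Z)-4-(1,3-dioxolan-2-yl)-3-methylbut-2-en-1-yl]-3-methylcyclopent-1-en-1-yl}oxy)silane
Product: 15 (3aR)-3a,6-dimethyl-3,3a,4,7-tetrahydroazulen-1(2H)-one, via β-alkoxy ketone 14 (not isolated)
Conditions: Me3SiOTf (0.2 equiv), CH2Cl2 (0.005 M), −78 to −40 °C; then DBU, 0 °C
Reagents that add atoms: none
Why: Me3SiOTf ionises the dioxolane to an oxocarbenium ion at C6, which is attacked by C5 of the regiodefined triethylsilyl enol ether (silyl transfer to the glycol oxygen regenerates the silyl triflate), and DBU then expels the 2-silyloxyethoxide from the β-alkoxy ketone 14 by E1cB elimination. The closest known reaction type is the intramolecular Mukaiyama aldol reaction of an enol silane with an acetal followed by aldol-type dehydration, an aldol condensation overall. The seven-membered ring closes in a 7-(enolexo)-exo-trig mode, helped by the Z-configured C8=C9 bond that holds C6 near C5. No stereocentre is kept from this step: the C5 and C6 centres of 14 are erased on purpose, because a tether that starts at C1 can reach the planar C5 only on the face of C10 (cis ring fusion), so both centres are set afterwards in step 7. The step needs regioselectivity for C5 over C3, which the enol silane from step 5 secures, and chemoselectivity towards the trisubstituted alkene, which cannot attack C6 without forming a three- or four-membered ring. High dilution should suppress intermolecular aldol reaction.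

Step 7
Reactants: 15 (3aR)-3a,6-dimethyl-3,3a,4,7-tetrahydroazulen-1(2H)-one
Product: 17 (3aR,8S,8aS)-8-hydroxy-3a,6-dimethyl-3,3a,4,7,8,8a-hexahydroazulen-1(2H)-one, via β-boryl ketone 16 (not isolated)
Conditions: B2pin2, CuCl (5 mol %), NaOtBu (10 mol %), (R,R)-QuinoxP* (6 mol %), MeOH (2 equiv), THF, rt; then DBU (0.2 equiv); then H2O2, pH 7 buffer, 0 °C
Reagents that add atoms: hydrogen peroxide, OO
Why: Copper-catalysed enantioselective conjugate borylation should deliver boron to the Si (α) face of C6 under ligand control; C5, α to the ketone, then equilibrates to the trans ring fusion with the C6 substituent equatorial (the cis-fused epimer would place either that substituent or C4 axial), and oxidation of the C–B bond occurs with retention.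

Step 8
Reactants: 17 (3aR,8S,8aS)-8-hydroxy-3a,6-dimethyl-3,3a,4,7,8,8a-hexahydroazulen-1(2H)-one
Product: 18 (3aR,8S,8aS)-8-{[tert-butyl(dimethyl)silyl]oxy}-3a,6-dimethyl-3,3a,4,7,8,8a-hexahydroazulen-1(2H)-one
Conditions: tBuMe2SiOTf, 2,6-lutidine, CH2Cl2, −78 °C
Reagents that add atoms: tert-butyldimethylsilyl trifluoromethanesulfonate, CC(C)(C)[Si](C)(C)OS(=O)(=O)C(F)(F)F
Why: Silylation of the secondary alcohol with the silyl triflate under non-enolising conditions protects O6 for the organometallic step.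

Step 9
Reactants: 19 vanillic acid (4-hydroxy-3-methoxybenzoic acid)
Product: 21 4-{[tert-butyl(dimethyl)silyl]oxy}-3-methoxybenzoyl chloride, via bis-silyl vanillate 20 (not isolated)
Conditions: tBuMe2SiCl (2.2 equiv), imidazole, DMF, rt; then (COCl)2, DMF (cat.), CH2Cl2, 0 °C to rt
Reagents that add atoms: tert-butyldimethylsilyl chloride, CC(C)(C)[Si](C)(C)Cl; oxalyl chloride, O=C(Cl)C(Cl)=O
Why: Silylation of phenol and acid, then conversion of the silyl ester into the acid chloride with oxalyl chloride and catalytic DMF (neutral conditions), should leave the aryl silyl ether intact.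

Step 10
Reactants: 18 (3aR,8S,8aS)-8-{[tert-butyl(dimethyl)silyl]oxy}-3a,6-dimethyl-3,3a,4,7,8,8a-hexahydroazulen-1(2H)-one; 21 4-{[tert-butyl(dimethyl)silyl]oxy}-3-methoxybenzoyl chloride
Product: 23 (1R,3aR,8S,8aS)-8-{[tert-butyl(dimethyl)silyl]oxy}-3a,6-dimethyl-1-(propan-2-yl)-1,2,3,3a,4,7,8,8a-octahydroazulen-1-yl 4-{[tert-butyl(dimethyl)silyl]oxy}-3-methoxybenzoate, via magnesium alkoxide 22 (not isolated)
Conditions: iPrMgCl, LaCl3·2LiCl, THF, −20 °C; then 21, −20 °C to rt
Reagents that add atoms: isopropylmagnesium chloride, CC(C)[Mg]Cl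
Why: LaCl3·2LiCl-promoted Grignard 1,2-addition should occur on the α face of the ketone, anti to the C5–C6 bond and to the angular methyl group, which sets C4 with O4 β (cis to C6), and the tertiary alkoxide is trapped as the ester by the acid chloride (alkoxide acylation).

Step 11
Reactants: 23 (1R,3aR,8S,8aS)-8-{[tert-butyl(dimethyl)silyl]oxy}-3a,6-dimethyl-1-(propan-2-yl)-1,2,3,3a,4,7,8,8a-octahydroazulen-1-yl 4-{[tert-butyl(dimethyl)silyl]oxy}-3-methoxybenzoate
Product: 24 (1R,3aR,8S,8aS)-8-hydroxy-3a,6-dimethyl-1-(propan-2-yl)-1,2,3,3a,4,7,8,8a-octahydroazulen-1-yl 4-hydroxy-3-methoxybenzoate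
Conditions: HF·pyridine, pyridine, THF, 0 °C to rt
Reagents that add atoms: none
Why: Buffered HF·pyridine should cleave the aryl and the secondary silyl ether (fluoride desilylation) without cleaving or migrating the tertiary ester.

Step 12
Reactants: 24 (1R,3aR,8S,8aS)-8-hydroxy-3a,6-dimethyl-1-(propan-2-yl)-1,2,3,3a,4,7,8,8a-octahydroazulen-1-yl 4-hydroxy-3-methoxybenzoate
Product: 25 (1R,3aR,5S,6R,8S,8aS)-5,6-epoxy-8-hydroxy-3a,6-dimethyl-1-(propan-2-yl)decahydroazulen-1-yl 4-hydroxy-3-methoxybenzoate (CNP0315707.1)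
Conditions: mCPBA, NaHCO3, CH2Cl2, 0 °C
Reagents that add atoms: 3-chloroperoxybenzoic acid, OOC(=O)c1cccc(Cl)c1
Why: Prilezhaev epoxidation of the only alkene should take place on the α face, guided by hydrogen bonding to the homoallylic C6 hydroxyl and by the axial C1 methyl group that shields the β face, which sets C8 and C9.

Compound list

1 | but-2-yn-1-ol | CC#CCO | starting material
2 | sodium cyclic alkenylalanate from 1 (Al on C3, cis to the CH2O group) | [Na+].COCCO[Al-]1(OCCOC)OCC=C1C | intermediate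
3 | (2Z)-3-iodobut-2-en-1-ol | OC/C=C(\I)C | intermediate
4 | (1,3-dioxolan-2-ylmethyl)zinc bromide | Br[Zn]CC1OCCO1 | starting material
5 | (2Z)-4-(1,3-dioxolan-2-yl)-3-methylbut-2-en-1-ol | OC/C=C(\CC1OCCO1)C | intermediate
6 | (2Z)-4-(1,3-dioxolan-2-yl)-3-methylbut-2-en-1-yl methanesulfonate | CS(=O)(=O)OC/C=C(\CC1OCCO1)C | intermediate
7 | 2-[(2Z)-4-chloro-2-methylbut-2-en-1-yl]-1,3-dioxolane | ClC/C=C(\CC1OCCO1)C | intermediate
8 | 3-ethoxycyclopent-2-en-1-one | CCOC1=CC(=O)CC1 | starting material
9 | [(2Z)-4-(1,3-dioxolan-2-yl)-3-methylbut-2-en-1-yl]barium chloride | Cl[Ba]C/C=C(\CC1OCCO1)C | intermediate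
10 | chlorobarium 1-[(2Z)-4-(1,3-dioxolan-2-yl)-3-methylbut-2-en-1-yl]-3-ethoxycyclopent-2-en-1-olate (racemic) | CCOC1=CC(O[Ba]Cl)(C/C=C(\CC2OCCO2)C)CC1 | intermediate
11 | 3-[(2Z)-4-(1,3-dioxolan-2-yl)-3-methylbut-2-en-1-yl]cyclopent-2-en-1-one | O=C1C=C(C/C=C(\CC2OCCO2)C)CC1 | intermediate
12 | dimethylaluminium enolate of (3R)-3-[(2Z)-4-(1,3-dioxolan-2-yl)-3-methylbut-2-en-1-yl]-3-methylcyclopentanone (enolate towards C5) | C[Al](C)OC1=C[C@@](C)(C/C=C(\CC2OCCO2)C)CC1 | intermediate
13 | triethyl({(3R)-3-[(2Z)-4-(1,3-dioxolan-2-yl)-3-methylbut-2-en-1-yl]-3-methylcyclopent-1-en-1-yl}oxy)silane | CC[Si](CC)(CC)OC1=C[C@@](C)(C/C=C(\CC2OCCO2)C)CC1 | intermediate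
14 | (3aR)-3a,6-dimethyl-8-{2-[(triethylsilyl)oxy]ethoxy}-3,3a,4,7,8,8a-hexahydroazulen-1(2H)-one (mixture at C8 and C8a) | O=C1CC[C@]2(C)CC=C(C)CC(OCCO[Si](CC)(CC)CC)C12 | intermediate
15 | (3aR)-3a,6-dimethyl-3,3a,4,7-tetrahydroazulen-1(2H)-one | O=C1CC[C@]2(C)CC=C(C)CC=C12 | intermediate
16 | (3aR,8S,8aR)-3a,6-dimethyl-8-(4,4,5,5-tetramethyl-1,3,2-dioxaborolan-2-yl)-3,3a,4,7,8,8a-hexahydroazulen-1(2H)-one (trans ring fusion, boron α) | O=C1CC[C@]2(C)CC=C(C)C[C@H](B3OC(C)(C)C(C)(C)O3)[C@@H]12 | intermediate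
17 | (3aR,8S,8aS)-8-hydroxy-3a,6-dimethyl-3,3a,4,7,8,8a-hexahydroazulen-1(2H)-one (trans ring fusion, OH α) | O=C1CC[C@]2(C)CC=C(C)C[C@H](O)[C@@H]12 | intermediate
18 | (3aR,8S,8aS)-8-{[tert-butyl(dimethyl)silyl]oxy}-3a,6-dimethyl-3,3a,4,7,8,8a-hexahydroazulen-1(2H)-one | O=C1CC[C@]2(C)CC=C(C)C[C@H](O[Si](C)(C)C(C)(C)C)[C@@H]12 | intermediate
19 | vanillic acid (4-hydroxy-3-methoxybenzoic acid) | COc1cc(C(=O)O)ccc1O | starting material
20 | tert-butyl(dimethyl)silyl 4-{[tert-butyl(dimethyl)silyl]oxy}-3-methoxybenzoate | COc1cc(C(=O)O[Si](C)(C)C(C)(C)C)ccc1O[Si](C)(C)C(C)(C)C | intermediate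
21 | 4-{[tert-butyl(dimethyl)silyl]oxy}-3-methoxybenzoyl chloride | COc1cc(C(Cl)=O)ccc1O[Si](C)(C)C(C)(C)C | intermediate
22 | chloromagnesium (1R,3aR,8S,8aS)-8-{[tert-butyl(dimethyl)silyl]oxy}-3a,6-dimethyl-1-(propan-2-yl)-1,2,3,3a,4,7,8,8a-octahydroazulen-1-olate | Cl[Mg]O[C@@]1(C(C)C)CC[C@]2(C)CC=C(C)C[C@H](O[Si](C)(C)C(C)(C)C)[C@H]21 | intermediate
23 | (1R,3aR,8S,8aS)-8-{[tert-butyl(dimethyl)silyl]oxy}-3a,6-dimethyl-1-(propan-2-yl)-1,2,3,3a,4,7,8,8a-octahydroazulen-1-yl 4-{[tert-butyl(dimethyl)silyl]oxy}-3-methoxybenzoate | COc1cc(C(=O)O[C@@]2(C(C)C)CC[C@]3(C)CC=C(C)C[C@H](O[Si](C)(C)C(C)(C)C)[C@H]32)ccc1O[Si](C)(C)C(C)(C)C | intermediate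
24 | (1R,3aR,8S,8aS)-8-hydroxy-3a,6-dimethyl-1-(propan-2-yl)-1,2,3,3a,4,7,8,8a-octahydroazulen-1-yl 4-hydroxy-3-methoxybenzoate | COc1cc(C(=O)O[C@@]2(C(C)C)CC[C@]3(C)CC=C(C)C[C@H](O)[C@H]32)ccc1O | intermediate
25 | (1R,3aR,5S,6R,8S,8aS)-5,6-epoxy-8-hydroxy-3a,6-dimethyl-1-(propan-2-yl)decahydroazulen-1-yl 4-hydroxy-3-methoxybenzoate (CNP0315707.1) | COc1cc(C(=O)O[C@@]2(C(C)C)CC[C@]3(C)C[C@@H]4O[C@]4(C)C[C@H](O)[C@H]32)ccc1O | target

Total step count: 12
Longest linear sequence: 11 steps (steps 1 to 8 and 10 to 12; step 9 is the side branch to the acid chloride)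

Steps most likely to fail

Step 6. The seven-membered ring closure may lose out to intermolecular aldol reaction, and the base used for the elimination may move the C8=C9 double bond into conjugation with the new enone. The fallback sets out from 13 and closes the ring with a samarium enolate instead of an enol silane. Bromination of 13 with N-bromosuccinimide in THF at −78 °C should give (3R)-2-bromo-3-[(2Z)-4-(1,3-dioxolan-2-yl)-3-methylbut-2-en-1-yl]-3-methylcyclopentan-1-one F1. Acetal hydrolysis with pyridinium tosylate in wet acetone should give (3Z)-5-[(1R)-2-bromo-1-methyl-3-oxocyclopentyl]-3-methylpent-3-enal F2. SmI2 in THF at −78 °C under high dilution should then effect an intramolecular Reformatsky-type aldol to (3aR)-8-hydroxy-3a,6-dimethyl-3,3a,4,7,8,8a-hexahydroazulen-1(2H)-one F3 as a mixture of epimers at C8 and C8a. Mesylation with MsCl and Et3N and elimination under these mild conditions brings the route back at 15.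

Step 7. Boron may be delivered to the wrong face of C6, or protonation at C5 may stay under kinetic control and leave the cis ring fusion. The fallback sets out from 15 and introduces the C6 oxygen as an epoxide. Nucleophilic epoxidation with tert-butyl hydroperoxide and DBU, in which the peroxide anion should add to C6 anti to the C1 methyl group, should give (3aR)-8,8a-epoxy-3a,6-dimethyl-3,3a,4,7,8,8a-hexahydroazulen-1(2H)-one with the oxirane oxygen trans to the C3a methyl group F4. SmI2 with MeOH in THF at −78 °C should cleave the C–O bond α to the ketone, and protonation with equilibration at C5 returns the route at 17.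

Step 10. The hindered, enolisable ketone may be enolised or reduced by β-hydride transfer in place of addition, and the crowded tertiary alkoxide may acylate slowly or take the silyl group from O6. The fallback sets out from 18 and separates the three events. Addition of prop-1-en-2-yllithium with CeCl3 in THF at −78 °C (no β-hydride on the reagent) should give (1S,3aR,8S,8aS)-8-{[tert-butyl(dimethyl)silyl]oxy}-3a,6-dimethyl-1-(prop-1-en-2-yl)-1,2,3,3a,4,7,8,8a-octahydroazulen-1-ol F5. Deprotonation with KN(SiMe3)2 at −78 °C and acylation with 21 should give (1S,3aR,8S,8aS)-8-{[tert-butyl(dimethyl)silyl]oxy}-3a,6-dimethyl-1-(prop-1-en-2-yl)-1,2,3,3a,4,7,8,8a-octahydroazulen-1-yl 4-{[tert-butyl(dimethyl)silyl]oxy}-3-methoxybenzoate F6. Selective hydrogenation of the 1,1-disubstituted alkene with H2 and RhCl(PPh3)3 in benzene returns the route at 23.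

Further compounds

F1 | step 6 | (3R)-2-bromo-3-[(2Z)-4-(1,3-dioxolan-2-yl)-3-methylbut-2-en-1-yl]-3-methylcyclopentan-1-one (mixture at C2) | O=C1CC[C@](C)(C/C=C(\CC2OCCO2)C)C1Br
F2 | step 6 | (3Z)-5-[(1R)-2-bromo-1-methyl-3-oxocyclopentyl]-3-methylpent-3-enal (mixture at the CHBr carbon) | O=C1CC[C@](C)(C/C=C(\CC=O)C)C1Br
F3 | step 6 | (3aR)-8-hydroxy-3a,6-dimethyl-3,3a,4,7,8,8a-hexahydroazulen-1(2H)-one (mixture at C8 and C8a) | O=C1CC[C@]2(C)CC=C(C)CC(O)C12
F4 | step 7 | (3aR)-8,8a-epoxy-3a,6-dimethyl-3,3a,4,7,8,8a-hexahydroazulen-1(2H)-one, oxirane oxygen trans to the C3a methyl group | O=C1CC[C@]2(C)CC=C(C)C[C@@H]3O[C@]123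
F5 | step 10 | (1S,3aR,8S,8aS)-8-{[tert-butyl(dimethyl)silyl]oxy}-3a,6-dimethyl-1-(prop-1-en-2-yl)-1,2,3,3a,4,7,8,8a-octahydroazulen-1-ol | O[C@@]1(C(C)=C)CC[C@]2(C)CC=C(C)C[C@H](O[Si](C)(C)C(C)(C)C)[C@H]21
F6 | step 10 | (1S,3aR,8S,8aS)-8-{[tert-butyl(dimethyl)silyl]oxy}-3a,6-dimethyl-1-(prop-1-en-2-yl)-1,2,3,3a,4,7,8,8a-octahydroazulen-1-yl 4-{[tert-butyl(dimethyl)silyl]oxy}-3-methoxybenzoate | COc1cc(C(=O)O[C@@]2(C(C)=C)CC[C@]3(C)CC=C(C)C[C@H](O[Si](C)(C)C(C)(C)C)[C@H]32)ccc1O[Si](C)(C)C(C)(C)C
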